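Locants follow germacrane numbering of the cyclodeca-1(10),4-diene ring: C6 bears the hydroxyl, C7 the isopropyl group (C11), C8 the coumarate. Everything rests on cutting C7–C8: the isopropyl-bearing C7 beside the C8 carbinol is read as a latent 2-propenyl homoallylic alcohol. One chromium-mediated intramolecular allylation of an open-chain ω-formyl allylic chloride closes the ten-membered carbocycle and sets C7 and C8, steered by a temporary silyloxy stereocentre at C6. That centre is then erased by oxidation and re-created by an Evans–Tishchenko reduction, in which the hemiacetal on O8 delivers hydride to C6 and keeps the p-coumaroyl group on O8, giving the anti-1,3-hydroxy ester of the target.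

Key step: step 14

Assumption: (R,R)-ProPhenol is taken to deliver the alkynyl group to the enal face that gives (S)-13; should its sense of induction be the reverse, the (S,S)-ligand is used.
Remarks: TBS = tert-butyldimethylsilyl, TBDPS = tert-butyldiphenylsilyl. The ten-membered 1,5-dienes (22 onward) are kept below 50 °C and purified on Et3N-deactivated silica, to avoid Cope rearrangement and acid-triggered transannular cyclisation.

Step 1
Reactants: 1 tert-butyl(but-3-yn-1-yloxy)dimethylsilane
Product: 3 (E)-tert-butyl[(4-iodo-3-methylbut-3-en-1-yl)oxy]dimethylsilane, via alkenylalane 2 (not isolated)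
Conditions: Me3Al, Cp2ZrCl2 (0.25 equiv), CH2Cl2, 0 °C to rt; then I2, THF, −30 °C
Reagents that add atoms: trimethylaluminium C[Al](C)C; iodine II
Why: Negishi zirconium-catalysed syn-carboalumination puts the methyl group on the internal and aluminium on the terminal alkyne carbon, and iodinolysis with retention should give the (E)-iodide that becomes the C10=C1 alkene.

Step 2
Reactants: 3 (E)-tert-butyl[(4-iodo-3-methylbut-3-en-1-yl)oxy]dimethylsilane; 4 (4-bromobut-1-yn-1-yl)trimethylsilane
Product: 6 (E)-tert-butyldimethyl{[3-methyl-8-(trimethylsilyl)oct-3-en-7-yn-1-yl]oxy}silane, via alkylzinc bromide 5 (not isolated)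
Conditions: 4, Zn dust, LiCl, THF, 50 °C; then 3, Pd(PPh3)4 (5 mol%), THF, rt to 40 °C
Reagents that add atoms: none
Why: Negishi sp2–sp3 coupling of a homopropargylic zinc reagent with an alkenyl iodide at zerovalent palladium proceeds with retention of the (E)-geometry, the silyl cap keeping the alkyne inert.

Step 3
Reactants: 6 (E)-tert-butyldimethyl{[3-methyl-8-(trimethylsilyl)oct-3-en-7-yn-1-yl]oxy}silane
Product: 7 (E)-tert-butyldimethyl[(3-methyloct-3-en-7-yn-1-yl)oxy]silane
Conditions: K2CO3, MeOH, rt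
Reagents that add atoms: none
Why: Methanolysis cleaves the alkynyl C–Si bond selectively (protodesilylation), whereas the TBS ether is stable to carbonate in methanol.

Step 4
Reactants: 8 1-(tert-butyldimethylsilyloxy)propan-2-one
Product: 9 ethyl (E)-4-(tert-butyldimethylsilyloxy)-3-methylbut-2-enoate
Conditions: (EtO)2P(O)CH2CO2Et, NaH, THF, 0 °C to rt; chromatography
Reagents that add atoms: triethyl phosphonoacetate CCOC(=O)CP(=O)(OCC)OCC
Why: Horner–Wadsworth–Emmons olefination of the methyl ketone should favour the (E)-enoate with the ester trans to the larger CH2OTBS group, the minor (Z)-isomer being removed by chromatography.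

Step 5
Reactants: 9 ethyl (E)-4-(tert-butyldimethylsilyloxy)-3-methylbut-2-enoate
Product: 10 (E)-4-(tert-butyldimethylsilyloxy)-3-methylbut-2-en-1-ol
Conditions: iBu2AlH (2.2 equiv), CH2Cl2, −78 °C
Reagents that add atoms: none
Why: Hydride reduction of the conjugated ester with iBu2AlH stops cleanly at the allylic alcohol by 1,2-addition without touching the alkene geometry.

Step 6
Reactants: 10 (E)-4-(tert-butyldimethylsilyloxy)-3-methylbut-2-en-1-ol
Product: 11 (E)-4-(tert-butyldimethylsilyloxy)-3-methylbut-2-enal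
Conditions: MnO2, CH2Cl2, rt
Reagents that add atoms: none
Why: Allylic oxidation with MnO2 under neutral conditions gives the enal (C6, C7, C11–C13) without E/Z isomerisation.

Step 7
Reactants: 7 (E)-tert-butyldimethyl[(3-methyloct-3-en-7-yn-1-yl)oxy]silane; 11 (E)-4-(tert-butyldimethylsilyloxy)-3-methylbut-2-enal
Product: 13 (4S,2E,9E)-1,12-bis(tert-butyldimethylsilyloxy)-2,10-dimethyldodeca-2,9-dien-5-yn-4-ol, via zinc alkynylide 12 (not isolated)
Conditions: 7 (2 equiv), Me2Zn, (R,R)-ProPhenol (10 mol%), Ph3PO (20 mol%), toluene, 0 °C; then 11, 0 °C to rt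
Reagents that add atoms: none
Why: Dinuclear zinc–ProPhenol catalysed asymmetric alkynylation of an enal, in which the chiral bimetallic pocket delivers the zinc alkynylide to one carbonyl face in a 1,2-addition, sets the temporary C6 stereocentre as (S).

Step 8
Reactants: 13 (4S,2E,9E)-1,12-bis(tert-butyldimethylsilyloxy)-2,10-dimethyldodeca-2,9-dien-5-yn-4-ol
Product: 15 (4S,2E,5Z,9E)-1,12-bis(tert-butyldimethylsilyloxy)-6-iodo-2,10-dimethyldodeca-2,5,9-trien-4-ol, via cyclic alkenylalanate 14 (not isolated)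
Conditions: NaAlH2(OCH2CH2OMe)2 (Red-Al), THF, 0 °C to rt; then I2, THF, −78 °C
Reagents that add atoms: iodine II
Why: Alkoxide-directed trans-hydroalumination of the propargylic alcohol delivers hydride to C5 and aluminium to C4 in a five-membered alanate, and iodinolysis with retention should give the (Z)-iodoalkene.

Step 9
Reactants: 15 (4S,2E,5Z,9E)-1,12-bis(tert-butyldimethylsilyloxy)-6-iodo-2,10-dimethyldodeca-2,5,9-trien-4-ol
Product: 16 (4R,2E,5E,9E)-1,12-bis(tert-butyldimethylsilyloxy)-2,6,10-trimethyldodeca-2,5,9-trien-4-ol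
Conditions: Me2CuLi (from MeLi and CuI, excess), Et2O, 0 °C
Reagents that add atoms: lithium dimethylcuprate [Li+].C[Cu-]C
Why: Corey–Posner substitution of the alkenyl iodide by the cuprate occurs with retention and gives the (E)-trisubstituted C4=C5 alkene with its C15 methyl (the descriptor at C6 changes only through priorities).

Step 10
Reactants: 16 (4R,2E,5E,9E)-1,12-bis(tert-butyldimethylsilyloxy)-2,6,10-trimethyldodeca-2,5,9-trien-4-ol
Product: 17 (4R,2E,5E,9E)-1,12-bis(tert-butyldimethylsilyloxy)-4-(tert-butyldiphenylsilyloxy)-2,6,10-trimethyldodeca-2,5,9-triene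
Conditions: TBDPSCl, imidazole, DMAP (cat.), DMF, rt
Reagents that add atoms: tert-butylchlorodiphenylsilane CC(C)(C)[Si](Cl)(c1ccccc1)c1ccccc1
Why: Silylation under non-acidic conditions protects the bis-allylic C6 hydroxyl with a group that is robust enough to outlive the cleavage of the two primary TBS ethers and is a poor leaving group.

Step 11
Reactants: 17 (4R,2E,5E,9E)-1,12-bis(tert-butyldimethylsilyloxy)-4-(tert-butyldiphenylsilyloxy)-2,6,10-trimethyldodeca-2,5,9-triene
Product: 18 (4R,2E,5E,9E)-4-(tert-butyldiphenylsilyloxy)-2,6,10-trimethyldodeca-2,5,9-triene-1,12-diol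
Conditions: HF·pyridine, pyridine, THF, 0 °C
Reagents that add atoms: none
Why: Buffered fluoride desilylation removes the two unhindered primary TBS ethers far faster than the hindered secondary TBDPS ether.

Step 12
Reactants: 18 (4R,2E,5E,9E)-4-(tert-butyldiphenylsilyloxy)-2,6,10-trimethyldodeca-2,5,9-triene-1,12-diol
Product: 19 (9R,3E,7E,10E)-9-(tert-butyldiphenylsilyloxy)-12-chloro-3,7,11-trimethyldodeca-3,7,10-trien-1-ol
Conditions: NCS, Me2S, CH2Cl2, −30 to 0 °C; aqueous work-up
Reagents that add atoms: N-chlorosuccinimide O=C1CCC(=O)N1Cl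
Why: Corey–Kim chlorination converts only the allylic C12 alkoxysulfonium salt into the unrearranged chloride by chloride displacement, whereas the non-allylic C8 hydroxyl is returned on work-up.

Step 13
Reactants: 19 (9R,3E,7E,10E)-9-(tert-butyldiphenylsilyloxy)-12-chloro-3,7,11-trimethyldodeca-3,7,10-trien-1-ol
Product: 20 (9R,3E,7E,10E)-9-(tert-butyldiphenylsilyloxy)-12-chloro-3,7,11-trimethyldodeca-3,7,10-trienal
Conditions: Dess–Martin periodinane, NaHCO3, CH2Cl2, 0 °C; used at once
Reagents that add atoms: none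
Why: Buffered Dess–Martin oxidation is mild enough to give the β,γ-unsaturated C8 aldehyde without shifting C10=C1 into conjugation and leaves the allylic chloride intact.

Step 14
Reactants: 20 (9R,3E,7E,10E)-9-(tert-butyldiphenylsilyloxy)-12-chloro-3,7,11-trimethyldodeca-3,7,10-trienal
Product: 22 (1(10)E,4E,6R,7R,8S)-6-(tert-butyldiphenylsilyloxy)germacra-1(10),4,11-trien-8-ol, via allylchromium dichloride 21 (not isolated)
Conditions: CrCl2 (8 equiv), THF, rt, slow addition of 20 over 12 h (final 2 mM); aq. NaHCO3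
Reagents that add atoms: none
Why: Two equivalents of CrCl2 (divalent chromium) reduce the C12–Cl bond to the allylchromium 21 (trivalent chromium), which equilibrates by 1,3-metal shift and adds through its γ-carbon C7 to the C8 aldehyde in a six-membered chair transition state. The closest known reaction type is the Nozaki–Hiyama–Kishi allylation used as a macrocyclisation of ω-formyl allylic halides. The ten-membered carbocycle closes 10-exo-trig at the carbonyl with SE2′ transposition of the allyl unit, so that C11=C12 is left as an exocyclic 2-propenyl group. C8 is controlled by the chair, since the (E)-allylchromium with C6 and the C9 chain both equatorial gives the 7,8-anti (ring-trans) relation. C7 is controlled by C6, because allylic 1,3-strain with the C11 methyl holds H6 in the allyl plane and the tether brings the aldehyde to the face carrying C5, which places OSi, propenyl and OH all pseudo-equatorial on a crown-like ring, so that the (6R) centre should lead to the C7 and C8 configurations of the target, (7R,8S) in the descriptors of 22. The step needs γ- over α-attack (inherent to allylchromium), ring closure over oligomerisation (slow addition, high dilution) and survival of the C6–O bond (a silyl ether is a poor leaving group for 1,4-elimination).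

Step 15
Reactants: 22 (1(10)E,4E,6R,7R,8S)-6-(tert-butyldiphenylsilyloxy)germacra-1(10),4,11-trien-8-ol
Product: 23 (1(10)E,4E,6R,7R,8S)-germacra-1(10),4,11-triene-6,8-diol
Conditions: TBAF, THF, rt
Reagents that add atoms: none
Why: Fluoride-induced desilylation frees the allylic C6 hydroxyl, whose configuration has done its work as control element.

Step 16
Reactants: 23 (1(10)E,4E,6R,7R,8S)-germacra-1(10),4,11-triene-6,8-diol
Product: 24 (1(10)E,4E,6R,7R,8S)-germacra-1(10),4-diene-6,8-diol
Conditions: H2 (1 atm), RhCl(PPh3)3 (10 mol%), benzene/EtOH, rt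
Reagents that add atoms: none
Why: Homogeneous hydrogenation with RhCl(PPh3)3 reduces the 1,1-disubstituted 2-propenyl alkene much faster than the two trisubstituted ring alkenes and turns it into the isopropyl group without touching a stereocentre.

Step 17
Reactants: 24 (1(10)E,4E,6R,7R,8S)-germacra-1(10),4-diene-6,8-diol
Product: 25 (1(10)E,4E,7R,8S)-8-hydroxygermacra-1(10),4-dien-6-one
Conditions: activated MnO2 (excess), CH2Cl2, rt
Reagents that add atoms: none
Why: MnO2 oxidises only the allylic C6 alcohol, leaving the non-allylic C8 hydroxyl, and the neutral conditions should avoid dehydration or epimerisation of the β-hydroxy enone.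

Step 18
Reactants: 26 (E)-3-(4-hydroxyphenyl)prop-2-enal
Product: 27 (E)-3-[4-(tert-butyldimethylsilyloxy)phenyl]prop-2-enal
Conditions: TBSCl, imidazole, DMF, rt
Reagents that add atoms: tert-butylchlorodimethylsilane CC(C)(C)[Si](C)(C)Cl
Why: Silylation masks the acidic phenol so that it cannot quench the samarium alkoxides of the next step.

Step 19
Reactants: 25 (1(10)E,4E,7R,8S)-8-hydroxygermacra-1(10),4-dien-6-one; 27 (E)-3-[4-(tert-butyldimethylsilyloxy)phenyl]prop-2-enal
Product: 28 (1(10)E,4E,6S,7S,8S)-6-hydroxygermacra-1(10),4-dien-8-yl (E)-3-[4-(tert-butyldimethylsilyloxy)phenyl]prop-2-enoate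
Conditions: SmI2 (0.3 equiv), 27 (5 equiv), THF, −10 °C
Reagents that add atoms: none
Why: In the Evans–Tishchenko reduction the trivalent samarium formed in the flask binds the C6 ketone and the hemiacetal of 27 on O8, and hydride shifts within a six-membered transition state to the C6 face syn to O8, which should give the 1,3-anti (6S) alcohol and leave the oxidised aldehyde as the cinnamate on O8 only.

Step 20
Reactants: 28 (1(10)E,4E,6S,7S,8S)-6-hydroxygermacra-1(10),4-dien-8-yl (E)-3-[4-(tert-butyldimethylsilyloxy)phenyl]prop-2-enoate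
Product: 29 (1(10)E,4E,6S,7S,8S)-6-hydroxygermacra-1(10),4-dien-8-yl (E)-3-(4-hydroxyphenyl)prop-2-enoate (CNP0178839.1)
Conditions: TBAF, AcOH (1:1), THF, 0 °C
Reagents that add atoms: none
Why: Buffered fluoride cleaves the labile aryl silyl ether, and the near-neutral medium should prevent 1,3-acyl migration to O6 and acid-induced transannular cyclisation of the 1,5-diene.

Compound list
1 | tert-butyl(but-3-yn-1-yloxy)dimethylsilane | C#CCCO[Si](C)(C)C(C)(C)C | starting material
2 | (E)-[4-(tert-butyldimethylsilyloxy)-2-methylbut-1-en-1-yl]dimethylalane | C[Al](C)/C=C(C)/CCO[Si](C)(C)C(C)(C)C | intermediate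
3 | (E)-tert-butyl[(4-iodo-3-methylbut-3-en-1-yl)oxy]dimethylsilane | I/C=C(C)/CCO[Si](C)(C)C(C)(C)C | intermediate
4 | (4-bromobut-1-yn-1-yl)trimethylsilane | C[Si](C)(C)C#CCCBr | starting material
5 | [4-(trimethylsilyl)but-3-yn-1-yl]zinc bromide | C[Si](C)(C)C#CCC[Zn]Br | intermediate
6 | (E)-tert-butyldimethyl{[3-methyl-8-(trimethylsilyl)oct-3-en-7-yn-1-yl]oxy}silane | C[Si](C)(C)C#CCC/C=C(C)/CCO[Si](C)(C)C(C)(C)C | intermediate
7 | (E)-tert-butyldimethyl[(3-methyloct-3-en-7-yn-1-yl)oxy]silane | C#CCC/C=C(C)/CCO[Si](C)(C)C(C)(C)C | intermediate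
8 | 1-(tert-butyldimethylsilyloxy)propan-2-one | CC(=O)CO[Si](C)(C)C(C)(C)C | starting material
9 | ethyl (E)-4-(tert-butyldimethylsilyloxy)-3-methylbut-2-enoate | CCOC(=O)/C=C(\C)CO[Si](C)(C)C(C)(C)C | intermediate
10 | (E)-4-(tert-butyldimethylsilyloxy)-3-methylbut-2-en-1-ol | OC/C=C(\C)CO[Si](C)(C)C(C)(C)C | intermediate
11 | (E)-4-(tert-butyldimethylsilyloxy)-3-methylbut-2-enal | O=C/C=C(\C)CO[Si](C)(C)C(C)(C)C | intermediate
12 | methylzinc alkynylide of 7 | C[Zn]C#CCC/C=C(C)/CCO[Si](C)(C)C(C)(C)C | intermediate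
13 | (4S,2E,9E)-1,12-bis(tert-butyldimethylsilyloxy)-2,10-dimethyldodeca-2,9-dien-5-yn-4-ol | CC(C)(C)[Si](C)(C)OCC/C(C)=C/CCC#C[C@@H](O)/C=C(\C)CO[Si](C)(C)C(C)(C)C | intermediate
14 | sodium cyclic alkenylalanate of 13 (aluminium bound to O6 and C4, two 2-methoxyethoxy ligands) | CC(C)(C)[Si](C)(C)OCC/C(C)=C/CCC1=C[C@H](/C=C(\C)CO[Si](C)(C)C(C)(C)C)O[Al-]1(OCCOC)OCCOC.[Na+] | intermediate
15 | (4S,2E,5Z,9E)-1,12-bis(tert-butyldimethylsilyloxy)-6-iodo-2,10-dimethyldodeca-2,5,9-trien-4-ol | CC(C)(C)[Si](C)(C)OCC/C(C)=C/CC/C(I)=C/[C@@H](O)/C=C(\C)CO[Si](C)(C)C(C)(C)C | intermediate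
16 | (4R,2E,5E,9E)-1,12-bis(tert-butyldimethylsilyloxy)-2,6,10-trimethyldodeca-2,5,9-trien-4-ol | CC(C)(C)[Si](C)(C)OCC/C(C)=C/CC/C(C)=C/[C@@H](O)/C=C(\C)CO[Si](C)(C)C(C)(C)C | intermediate
17 | (4R,2E,5E,9E)-1,12-bis(tert-butyldimethylsilyloxy)-4-(tert-butyldiphenylsilyloxy)-2,6,10-trimethyldodeca-2,5,9-triene | CC(C)(C)[Si](C)(C)OCC/C(C)=C/CC/C(C)=C/[C@@H](O[Si](c1ccccc1)(c1ccccc1)C(C)(C)C)/C=C(\C)CO[Si](C)(C)C(C)(C)C | intermediate
18 | (4R,2E,5E,9E)-4-(tert-butyldiphenylsilyloxy)-2,6,10-trimethyldodeca-2,5,9-triene-1,12-diol | OCC/C(C)=C/CC/C(C)=C/[C@@H](O[Si](c1ccccc1)(c1ccccc1)C(C)(C)C)/C=C(\C)CO | intermediate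
19 | (9R,3E,7E,10E)-9-(tert-butyldiphenylsilyloxy)-12-chloro-3,7,11-trimethyldodeca-3,7,10-trien-1-ol | OCC/C(C)=C/CC/C(C)=C/[C@@H](O[Si](c1ccccc1)(c1ccccc1)C(C)(C)C)/C=C(\C)CCl | intermediate
20 | (9R,3E,7E,10E)-9-(tert-butyldiphenylsilyloxy)-12-chloro-3,7,11-trimethyldodeca-3,7,10-trienal | O=CC/C(C)=C/CC/C(C)=C/[C@@H](O[Si](c1ccccc1)(c1ccccc1)C(C)(C)C)/C=C(\C)CCl | intermediate
21 | allylchromium dichloride of 20 (trivalent chromium on C12) | O=CC/C(C)=C/CC/C(C)=C/[C@@H](O[Si](c1ccccc1)(c1ccccc1)C(C)(C)C)/C=C(\C)C[Cr](Cl)Cl | intermediate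
22 | (1(10)E,4E,6R,7R,8S)-6-(tert-butyldiphenylsilyloxy)germacra-1(10),4,11-trien-8-ol | C/C1=C\[C@@H](O[Si](c2ccccc2)(c2ccccc2)C(C)(C)C)[C@H](C(C)=C)[C@@H](O)C/C(C)=C/CC1 | intermediate
23 | (1(10)E,4E,6R,7R,8S)-germacra-1(10),4,11-triene-6,8-diol | C/C1=C\[C@@H](O)[C@H](C(C)=C)[C@@H](O)C/C(C)=C/CC1 | intermediate
24 | (1(10)E,4E,6R,7R,8S)-germacra-1(10),4-diene-6,8-diol | C/C1=C\[C@@H](O)[C@H](C(C)C)[C@@H](O)C/C(C)=C/CC1 | intermediate
25 | (1(10)E,4E,7R,8S)-8-hydroxygermacra-1(10),4-dien-6-one | C/C1=C\C(=O)[C@H](C(C)C)[C@@H](O)C/C(C)=C/CC1 | intermediate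
26 | (E)-3-(4-hydroxyphenyl)prop-2-enal | O=C/C=C/c1ccc(O)cc1 | starting material
27 | (E)-3-[4-(tert-butyldimethylsilyloxy)phenyl]prop-2-enal | O=C/C=C/c1ccc(O[Si](C)(C)C(C)(C)C)cc1 | intermediate
28 | (1(10)E,4E,6S,7S,8S)-6-hydroxygermacra-1(10),4-dien-8-yl (E)-3-[4-(tert-butyldimethylsilyloxy)phenyl]prop-2-enoate | C/C1=C\[C@H](O)[C@H](C(C)C)[C@@H](OC(=O)/C=C/c2ccc(O[Si](C)(C)C(C)(C)C)cc2)C/C(C)=C/CC1 | intermediate
29 | (1(10)E,4E,6S,7S,8S)-6-hydroxygermacra-1(10),4-dien-8-yl (E)-3-(4-hydroxyphenyl)prop-2-enoate | C/C1=C\[C@H](O)[C@H](C(C)C)[C@@H](OC(=O)/C=C/c2ccc(O)cc2)C/C(C)=C/CC1 | target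

Total step count: 20. Longest linear sequence: 16 steps (1–3, 7–17, 19, 20).

Steps most likely to fail

Step 14 (ring closure). Intermolecular coupling may outrun closure of the strained ten-membered ring, the allylchromium may lose the C6 silyloxy group by 1,4-elimination, or face selection at C7 may be poor. The fallback sets out from 20 and replaces the reducing metal by a tandem borylation–allylboration. B2pin2 with Pd2(dba)3 (zerovalent palladium) in dilute toluene at 50 °C should convert the allylic chloride into the pinacol allylboronate (9S,3E,7E,10E)-9-(tert-butyldiphenylsilyloxy)-3,7,11-trimethyl-12-(4,4,5,5-tetramethyl-1,3,2-dioxaborolan-2-yl)dodeca-3,7,10-trienal F1. This is not isolated; it adds to its own aldehyde through a boron-centred chair without a Lewis acid, with the same anti course and the same control by C6. Aqueous work-up of the borate returns the route to 22.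

Step 19 (Evans–Tishchenko). The samarium alkoxide may open the strained ring by retro-aldol cleavage, hemiacetal formation at the hindered C8 hydroxyl may be slow, or the acyl group may migrate to O6. The fallback sets out from 25 and separates reduction from acylation. Saksena–Evans reduction (Me4NBH(OAc)3, MeCN/AcOH, −30 °C) delivers hydride internally from the C8 acetoxyborate in an acidic medium free of alkoxide and should give the anti-diol (1(10)E,4E,6S,7R,8S)-germacra-1(10),4-diene-6,8-diol F2. Pinnick oxidation of 27 (NaClO2, NaH2PO4, 2-methylbut-2-ene) gives (E)-3-[4-(tert-butyldimethylsilyloxy)phenyl]prop-2-enoic acid F3. Carbodiimide esterification (EDC·HCl, DMAP, CH2Cl2, 0 °C) with one equivalent of F3 should acylate the pseudo-equatorial C8 hydroxyl, trans to the isopropyl group, ahead of the allylic C6 hydroxyl, which is cis to it, and so come back at 28.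

Step 16 (hydrogenation). Reduction of the 2-propenyl group, flanked by two carbinols, may be sluggish, or the rhodium hydride may reduce or isomerise the strained ring alkenes. The fallback sets out from 22, avoids the metal and changes the order. Diimide (2-nitrobenzenesulfonyl hydrazide, Et3N, CH2Cl2, rt) should reduce only the 1,1-disubstituted alkene of the silyl ether, whose bulky group also shields C4=C5, to give (1(10)E,4E,6R,7R,8S)-6-(tert-butyldiphenylsilyloxy)germacra-1(10),4-dien-8-ol F4. TBAF in THF then removes the silyl group and comes back at 24.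

Further compounds
F1 | step 14 | (9S,3E,7E,10E)-9-(tert-butyldiphenylsilyloxy)-3,7,11-trimethyl-12-(4,4,5,5-tetramethyl-1,3,2-dioxaborolan-2-yl)dodeca-3,7,10-trienal | O=CC/C(C)=C/CC/C(C)=C/[C@@H](O[Si](c1ccccc1)(c1ccccc1)C(C)(C)C)/C=C(\C)CB1OC(C)(C)C(C)(C)O1
F2 | step 19 | (1(10)E,4E,6S,7R,8S)-germacra-1(10),4-diene-6,8-diol | C/C1=C\[C@H](O)[C@H](C(C)C)[C@@H](O)C/C(C)=C/CC1
F3 | step 19 | (E)-3-[4-(tert-butyldimethylsilyloxy)phenyl]prop-2-enoic acid | O=C(O)/C=C/c1ccc(O[Si](C)(C)C(C)(C)C)cc1
F4 | step 16 | (1(10)E,4E,6R,7R,8S)-6-(tert-butyldiphenylsilyloxy)germacra-1(10),4-dien-8-ol | C/C1=C\[C@@H](O[Si](c2ccccc2)(c2ccccc2)C(C)(C)C)[C@H](C(C)C)[C@@H](O)C/C(C)=C/CC1
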